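Late in the winter run, with starting material down to 0.8%, target falls from 82.4% at 10.0 h to 34.4% at 50.0 h. I begin from that slow decay, and the flask asked about is this same flask.

the same everywhere: gas phase 200 mM (held)

| charge | starting material | remark | time |
|---|---|---|---|
| winter | 2 M | the very flask that is asked about, followed so far |  |
| flask | 2.0 M |  | 4.0 d |

winter run (percent of the starting material charged)

| time / h | target / % | starting material / % |
|---|---|---|
| 1.00 | 61.9 | 38.4 |
| 2.00 | 84.7 | 14.0 |
| 5.00 | 91.2 | 0.8 |
| 10.0 | 82.4 | 0.8 |
| 20.0 | 66.3 | 0 |
| 50.0 | 34.4 | 0.1 |

(scatter of a reading: 0.5 percentage points)

- what was read earlier has a scatter of 0.5 percentage points, one standard deviation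
- at the start none of the gas phase is in solution

- time up to 4.0 d at which target stands highest
- the amount of target, in percent of the starting material charged, at that time

With the gas phase held, I treat both falls as first order (pseudo-first-order). I read the loss constant of target, kP, from those two late readings, and that of starting material, kA, from its first two readings:

kP = 0.0218 /h
kA = 1.01 /h
S = kA/kP = 46.2

This S, the selectivity factor, counts the lifetimes of starting material that fit into one lifetime of target.

Here is the oddity: one lifetime of starting material costs target about 2.16% of itself, yet at 5.00 h, with starting material at 0.8%, 8.00% of the charge is missing.

So I count turnovers. Target peaks when its gain equals its loss, which happens once starting material stands at 1/S of target. That takes about ln S lifetimes, and each of them costs target its 1/S: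

n = ln S = 3.83 lifetimes
best time = n/(kA − kP) = 0.162 d
height = exp(−n/(S − 1)) = 91.9%
shortfall of target from the charge at the peak = 8.13%
of that, still starting material, 1/S of target = 1.99%
of that, target already lost = 6.14%

The gap is therefore several lifetimes' cost, not one.

The forecast gives 91.9% at 0.17 d, a little later than my time, and notes that “The maximum is flat”. The flask gives 91.8% at 0.164 d.

    gas phase ⇌ dissolved gas, rate k1*(csat - [dissolved gas]) (kL = 270 /h)
    starting material + dissolved gas → target (k = 5.00 /M/h)
    dissolved gas + target → over-reacted product (k = 0.110 /M/h)

Without the step from dissolved gas + target to over-reacted product, the same flask reaches 100% instead of 91.8%. That difference of 8.2 percentage points is not all over-reacted product: at the best time the flask holds 6.21% of it and 2.02% of starting material, against my 6.14% and 1.99% from S. Both steps use dissolved gas, and I carry S to the neighbour flask charged with 1.2 M of starting material: n and S again give 91.9%, and that flask reaches 91.8%.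

The data come from a simulation with constants of no real substance; scatter was added.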